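Two lengths and one choice are asked of two flasks, which differ in their charge of initiator.

    initiator → spent initiator B (k1 = 0.577 s⁻¹)
    free monomer + living end → monomer in chains + living end, rate k2*[living end]*[free monomer] (k2 = 1140 M⁻¹ s⁻¹)
    free monomer + initiator → living end + monomer in chains (k3 = 968 M⁻¹ s⁻¹)
    living end + transfer agent → dead chain (k4 = 815 M⁻¹ s⁻¹)
    2 initiator → spent initiator A (k5 = 1190 M⁻¹ s⁻¹)

- Monday's: free monomer 0.0010 M; transfer agent 0.0100 mM; initiator 95 µM; time 1.0 min
- Saturday's: free monomer 0.0010 M; transfer agent 0.0100 mM; initiator 50 µM; time 1.0 min

- which of the two ends with the longer chains by the average number of monomer units in a chain (chains begun, living or dead) ("neither" if they lie within 10%) (Monday's / Saturday's / neither)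
- average number of monomer units in a chain (chains begun, living or dead) at the end, Monday's
- average number of monomer units in a chain (chains begun, living or dead) at the end, Saturday's

- a doubled species enters its step squared and goes two at a time
- the average divides the monomer in chains by the number of chains begun, living and dead together
- run time (Monday's): 1.0 min

**Chains begun.** The half-life of initiator by its plain decay alone, 1.2 s, is far shorter than the run, so chains begin early, while free monomer stands near its charge. At the start, initiator enters chains at 0.968 s⁻¹, decays at 0.577 s⁻¹ and, on Monday's, pairs off at 0.226 s⁻¹. The share f entering chains, the initiator efficiency, is estimated at these start rates as 54.7% on Monday's and 58.2% on Saturday's; it is a start share, not the share over the whole run.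

**One number.** Free monomer charged per chain begun, reckoned with these start shares, comes to 19.3 on Monday's and 34.4 on Saturday's. This ceiling length, c(free monomer)/(f·c(initiator)), is the reckoned average length once every free monomer has entered a chain. Saturday's ceiling is 1.78 times Monday's, well past the 10% margin.

**Is it enough?** Not for the lengths, since a ceiling takes time to reach. With every end counted as living, free monomer falls pseudo-first-order at k2·f·c(initiator), so the conversions are 97.1% on Monday's and 86.3% on Saturday's. Ceiling times conversion gives 18.7 for Monday's and 29.7 for Saturday's, so the longer chains are Saturday's. The charge of transfer agent, 0.0100 mM, is smaller than Saturday's 29.1 µM of chains, but it kills ends, so these figures lean high.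

**The result.** The forecast named Saturday's, with 17.7 for Monday's and 27.7 for Saturday's, noting that “the survivors keep propagating”. The simulation gives Saturday's, with 17.7 and 27.7.

**The neighbour.** At 10.0 min, Saturday's reads 33.5, under its reckoned ceiling. Saturday's recipe with free monomer cut to 2.5 × 10⁻⁴ M has a start share of 25.8% and a reckoned ceiling of 19.4, lower than Saturday's. Its reckoned conversion is 58.6%, which makes the length 11.4. The simulation gives that flask 10.2, with 45.0% of its charged free monomer left.

All constants were set for the occasion.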